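**Retrosynthetic overview**
1. Names used: ring A = dihydrofuran O–C1=C2–C3–C4(CH3). Ring B = butenolide O–C6–C7=C11(C13H2OAc)–C12(=O). Ring C = nine-membered ring C4–C5=C6–C7–C8(OAc)–C9–C10(CH3)(OH)–C1–O.
2. Ring C is closed last, at C5=C6, by a one-flask silylative vinylogous Mukaiyama condensation that also eliminates both acetal methoxy groups.
3. Enabling feature: C5=C6 joins the acidic C6H2 of ring B (a latent 2-silyloxyfuran) to a non-enolisable C5 acetal on quaternary C4. With rings A and B in place, five rotatable bonds separate C5 and C6, and ring C accepts only the C4/C7-cis (E) alkene.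
4. Ring A comes from 5-endo-dig addition of C4–OH to a C1≡C2 alkyne. C7–C8 comes from a Nozaki–Hiyama–Kishi union of a ring B iodide with a C8 aldehyde. C10 and C4 come from catalytic asymmetric allyl- and propargylboration.
5. Ring order: B (iodolactonisation of an allenoate), then A, then C. Desilylation and C13 acetylation finish the route.

Key step: step 12

Remark: the sense of induction of the two biphenol-catalysed boronate additions and of the chromium ligand is assumed to be selectable through the antipode of catalyst or ligand.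

Step 1
Reactants: 1 but-2-yne-1,4-diol
Product: 2 4-(tert-butyldimethylsilyloxy)but-2-yn-1-ol
Conditions: NaH (1 equiv), THF, 0 °C; TBSCl (1 equiv), rt
Reagents that add atoms: tert-butyldimethylsilyl chloride, CC(C)(C)[Si](C)(C)Cl
Why: O-silylation of the sparingly soluble monosodium alkoxide of a symmetric diol favours the mono-ether.

Step 2
Reactants: 2 4-(tert-butyldimethylsilyloxy)but-2-yn-1-ol
Product: 3 4-(tert-butyldimethylsilyloxy)but-2-ynyl methyl carbonate
Conditions: ClCO2Me, pyridine, CH2Cl2, 0 °C
Reagents that add atoms: methyl chloroformate, COC(=O)Cl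
Why: Simple O-acylation of a primary propargylic alcohol installs the leaving group for the carbonylation.

Step 3
Reactants: 3 4-(tert-butyldimethylsilyloxy)but-2-ynyl methyl carbonate
Product: 4 methyl 2-[(tert-butyldimethylsilyloxy)methyl]buta-2,3-dienoate
Conditions: Pd(OAc)2 (2 mol %), PPh3 (8 mol %), CO (10 atm), MeOH, 45 °C
Reagents that add atoms: carbon monoxide, [C-]#[O+]
Why: In this palladium-catalysed carbonylation of a propargylic carbonate, SN2'-type oxidative addition to zerovalent palladium gives an allenylpalladium methoxide, and CO insertion then gives the 2,3-dienoate with loss of CO2.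

Step 4
Reactants: 4 methyl 2-[(tert-butyldimethylsilyloxy)methyl]buta-2,3-dienoate
Product: 5 3-[(tert-butyldimethylsilyloxy)methyl]-4-iodofuran-2(5H)-one (ring B iodide)
Conditions: I2 (2 equiv), MeCN–H2O (15:1), rt
Reagents that add atoms: iodine, II
Why: In this iodolactonisation of a 2,3-allenoate, iodine adds to the central allene carbon (C7), the ester carbonyl oxygen closes on C6, and the methyl group leaves as MeI, which closes ring B and leaves the C7–I handle.

Step 5
Reactants: 6 1,1-dimethoxypropan-2-one
Product: 7 (2S)-1,1-dimethoxy-2-methylpent-4-yn-2-ol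
Conditions: allenylboronic acid pinacol ester (1.5 equiv), 3,3'-Br2-BINOL (10 mol %, antipode chosen for S), toluene, rt; aq. work-up
Reagents that add atoms: allenylboronic acid pinacol ester, C=C=CB1OC(C)(C)C(C)(C)O1
Why: This is a chiral-biphenol-catalysed asymmetric propargylboration of a ketone (SE2' transfer through a closed six-membered transition state), in which the catalyst-bound boronate distinguishes CH3 from CH(OMe)2 and sets C4 as S.

Step 6
Reactants: 7 (2S)-1,1-dimethoxy-2-methylpent-4-yn-2-ol
Product: 8 (6S)-6-hydroxy-7,7-dimethoxy-6-methylhept-3-yn-2-one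
Conditions: n-BuLi (2.1 equiv), THF, −78 °C; MeC(O)N(OMe)Me, −78 → −20 °C; cold aq. quench
Reagents that add atoms: N-methoxy-N-methylacetamide, CC(=O)N(C)OC
Why: In this Weinreb ketone synthesis the alkoxide/acetylide dianion is acylated at carbon and the chelated tetrahedral adduct prevents over-addition, while C4 is untouched.

Step 7
Reactants: 8 (6S)-6-hydroxy-7,7-dimethoxy-6-methylhept-3-yn-2-one
Product: 9 (4S,8S)-9,9-dimethoxy-4,8-dimethylnon-1-en-5-yne-4,8-diol
Conditions: allylB(OiPr)2 (2 equiv), 3,3'-Br2-BINOL (15 mol %, antipode chosen for S), PhCF3–toluene, −35 °C; aq. work-up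
Reagents that add atoms: diisopropyl allylboronate, C=CCB(OC(C)C)OC(C)C
Why: This chiral-biphenol-catalysed asymmetric allylboration adds 1,2 to the methyl alkynyl ketone through a chair transition state, and the catalyst alone sets C10 as S because C4 is remote.

Step 8
Reactants: 9 (4S,8S)-9,9-dimethoxy-4,8-dimethylnon-1-en-5-yne-4,8-diol
Product: 10 (3S,7S)-3,7-dihydroxy-8,8-dimethoxy-3,7-dimethyloct-4-ynal
Conditions: OsO4 (2 mol %), NaIO4 (4 equiv), 2,6-lutidine, dioxane–H2O, rt
Reagents that add atoms: sodium periodate, [Na+].[O-]I(=O)(=O)=O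
Why: The Lemieux–Johnson oxidation cleaves only the terminal alkene, since the internal alkyne, acetal and tertiary alcohols are inert and the lutidine buffer suppresses retro-aldol cleavage.

Step 9
Reactants: 10 (3S,7S)-3,7-dihydroxy-8,8-dimethoxy-3,7-dimethyloct-4-ynal; 5 3-[(tert-butyldimethylsilyloxy)methyl]-4-iodofuran-2(5H)-one
Product: 11 4-[(1S,3S,7S)-1,3,7-trihydroxy-8,8-dimethoxy-3,7-dimethyloct-4-yn-1-yl]-3-[(tert-butyldimethylsilyloxy)methyl]furan-2(5H)-one
Conditions: CrCl2 (4 equiv), NiCl2 (2 mol %), chiral oxazoline-sulfonamide ligand (4.4 equiv), Et3N, THF, rt; aq. work-up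
Reagents that add atoms: none
Why: In this Nozaki–Hiyama–Kishi coupling nickel inserts into C7–I and transfers the vinyl group to chromium, the resulting vinylchromium adds only to the aldehyde in the presence of lactone, acetal, alkyne and free tertiary alcohols, and the chiral ligand on chromium sets C8 as S.

Step 10
Reactants: 11 the triol from step 9
Product: 12 (1S,3S,7S)-1-{4-[(tert-butyldimethylsilyloxy)methyl]-5-oxo-2,5-dihydrofuran-3-yl}-3,7-dihydroxy-8,8-dimethoxy-3,7-dimethyloct-4-yn-1-yl acetate
Conditions: Ac2O (1.2 equiv), pyridine, DMAP (5 mol %), CH2Cl2, 0 °C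
Reagents that add atoms: acetic anhydride, CC(=O)OC(C)=O
Why: Only the secondary C8 alcohol is acylated while both tertiary alcohols stay free, and this also prevents C8–OH from attacking the alkyne in step 11.

Step 11
Reactants: 12 the C8 acetate from step 10
Product: 13 (1S,3S)-1-{4-[(tert-butyldimethylsilyloxy)methyl]-5-oxo-2,5-dihydrofuran-3-yl}-3-[(5S)-5-(dimethoxymethyl)-5-methyl-4,5-dihydrofuran-2-yl]-3-hydroxybutyl acetate
Conditions: Ph3PAuNTf2 (3 mol %), 4 Å MS, toluene, 0 °C → rt; filtration through Et3N-deactivated silica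
Reagents that add atoms: none
Why: This is a 5-endo-dig cycloisomerisation of a homopropargylic alcohol to a 2,3-dihydrofuran under catalysis by monovalent gold, and C4–OH is the only hydroxyl able to reach the alkyne because C10–OH is propargylic and C8–O is acetylated.

Step 12
Reactants: 13 the ring A / ring B acetal from step 11
Product: 16 ring C macrocycle (E-C5=C6; 10-O-SiMe3; 13-O-TBS; 8-OAc), via bis-silylated 2-silyloxyfuran 14 (not isolated), via C5-methoxy macrocycle 15 (not isolated)
Conditions: iPr2NEt (4 equiv), TMSOTf (5 equiv), CH2Cl2 (0.002 M, slow addition of 13), −78 → 0 °C; aq. NaHCO3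
Reagents that add atoms: trimethylsilyl trifluoromethanesulfonate, C[Si](C)(C)OS(=O)(=O)C(F)(F)F
Why: Proposed new method: TMSOTf/iPr2NEt first caps C10–OH and soft-enolises ring B to the aromatic 2-silyloxyfuran 14, free TMSOTf then ionises the C5 dimethyl acetal, and C6 (the furan α-carbon) attacks the C5 oxocarbenium ion in a 9-exo-trig vinylogous Mukaiyama closure to give 15. Renewed enol silylation of 15 turns the remaining C5–OMe into a furfuryl-type leaving group, and its TMSOTf-assisted loss (a 1,6-elimination) gives the C5=C6 ylidene butenolide. The closest known reaction types are the one-pot silyl triflate/amine enol-silane formation–Mukaiyama addition to dimethyl acetals with loss of methanol, the silyl triflate/amine route from butenolides to γ-ylidene butenolides, and intramolecular vinylogous aldol closure of oxa-bridged nine-membered rings, and merging them on a medium ring is what is new. No lasting stereocentre is made, because C5 and C6 of 15 are erased, and the alkene geometry is controlled by ring C, which can hold C4 and C7 only cis (the E isomer that is disfavoured in open-chain cases). The step needs γ- over α-attack (secured by furan electronics and the substituted C11), cyclisation over oligomerisation (high dilution, and two rings plus two quaternary carbons leave five rotatable bonds between C5 and C6), and ionisation of the acetal rather than of C10–O or protonation of the enol ether (amine buffer, no protic acid, at or below 0 °C).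

Step 13
Reactants: 16 ring C macrocycle
Product: 17 13-hydroxy-10-hydroxy macrocycle (8-OAc retained)
Conditions: Et3N·3HF (5 equiv), Et3N (2 equiv), THF, 0 °C → rt
Reagents that add atoms: none
Why: Fluoride cleaves both Si–O bonds under buffered, nearly neutral conditions that should spare the acetate, the enol ether and the ylidene butenolide.

Step 14
Reactants: 17 13-hydroxy-10-hydroxy macrocycle
Product: 18 target CNP0144020.1
Conditions: Ac2O (1.5 equiv), pyridine, CH2Cl2, 0 °C
Reagents that add atoms: acetic anhydride, CC(=O)OC(C)=O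
Why: The primary allylic C13 alcohol is acylated selectively because the tertiary C10–OH is inert without forcing catalysis, and no stereocentre is touched.

**Compound list**
1 | but-2-yne-1,4-diol | OCC#CCO | starting material
2 | 4-(tert-butyldimethylsilyloxy)but-2-yn-1-ol | CC(C)(C)[Si](C)(C)OCC#CCO | intermediate
3 | 4-(tert-butyldimethylsilyloxy)but-2-ynyl methyl carbonate | CC(C)(C)[Si](C)(C)OCC#CCOC(=O)OC | intermediate
4 | methyl 2-[(tert-butyldimethylsilyloxy)methyl]buta-2,3-dienoate | C=C=C(CO[Si](C)(C)C(C)(C)C)C(=O)OC | intermediate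
5 | 3-[(tert-butyldimethylsilyloxy)methyl]-4-iodofuran-2(5H)-one | O=C1OCC(I)=C1CO[Si](C)(C)C(C)(C)C | intermediate
6 | 1,1-dimethoxypropan-2-one | CC(=O)C(OC)OC | starting material
7 | (2S)-1,1-dimethoxy-2-methylpent-4-yn-2-ol | C#CC[C@](C)(O)C(OC)OC | intermediate
8 | (6S)-6-hydroxy-7,7-dimethoxy-6-methylhept-3-yn-2-one | CC(=O)C#CC[C@](C)(O)C(OC)OC | intermediate
9 | (4S,8S)-9,9-dimethoxy-4,8-dimethylnon-1-en-5-yne-4,8-diol | C=CC[C@](C)(O)C#CC[C@](C)(O)C(OC)OC | intermediate
10 | (3S,7S)-3,7-dihydroxy-8,8-dimethoxy-3,7-dimethyloct-4-ynal | O=CC[C@](C)(O)C#CC[C@](C)(O)C(OC)OC | intermediate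
11 | coupling product, C8 (S) alcohol | O=C1OCC(=C1CO[Si](C)(C)C(C)(C)C)[C@@H](O)C[C@](C)(O)C#CC[C@](C)(O)C(OC)OC | intermediate
12 | C8 acetate of 11 | O=C1OCC(=C1CO[Si](C)(C)C(C)(C)C)[C@@H](OC(C)=O)C[C@](C)(O)C#CC[C@](C)(O)C(OC)OC | intermediate
13 | ring A dihydrofuran acetal (key precursor) | O=C1OCC(=C1CO[Si](C)(C)C(C)(C)C)[C@@H](OC(C)=O)C[C@](C)(O)C2=CC[C@](C)(O2)C(OC)OC | intermediate
14 | bis-silylated 2-silyloxyfuran (not isolated) | C[Si](C)(C)Oc1occ([C@@H](OC(C)=O)C[C@](C)(O[Si](C)(C)C)C2=CC[C@](C)(O2)C(OC)OC)c1CO[Si](C)(C)C(C)(C)C | intermediate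
15 | C5-methoxy macrocycle, C5/C6 epimers (not isolated) | CC(C)(C)[Si](C)(C)OCC1=C2C(C(OC)[C@]3(C)CC=C(O3)[C@@](C)(O[Si](C)(C)C)C[C@@H]2OC(C)=O)OC1=O | intermediate
16 | ring C macrocycle, 10-O-SiMe3, 13-O-TBS | CC(C)(C)[Si](C)(C)OCC1=C2/C(=C\[C@]3(C)CC=C(O3)[C@@](C)(O[Si](C)(C)C)C[C@@H]2OC(C)=O)OC1=O | intermediate
17 | 13-hydroxy-10-hydroxy macrocycle | OCC1=C2/C(=C\[C@]3(C)CC=C(O3)[C@@](C)(O)C[C@@H]2OC(C)=O)OC1=O | intermediate
18 | CNP0144020.1, (4S,8S,10S,5E)-8,13-diacetoxy-1,4-epoxy-10-hydroxygermacra-1,5,7(11)-trien-12,6-olide | CC(=O)OCC1=C2/C(=C\[C@]3(C)CC=C(O3)[C@@](C)(O)C[C@@H]2OC(C)=O)OC1=O | target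

**Step count:** 14 steps in total. The longest linear sequence is 10 steps (steps 5–14, from 6).

**Steps most likely to fail**

1. **Step 12.** Oligomerisation may outrun the nine-membered closure, or free silyl triflate may ionise C10–O or degrade the enol ether before the hindered, inductively deactivated C5 acetal ionises.
   - The fallback uses known chemistry. The electrophile becomes a free aldehyde that is liberated before ring A exists, and the elimination becomes a base-induced E1cB.
   - It sets out from 12. Aqueous TFA in CH2Cl2 at 0 °C hydrolyses the acetal to the hydroxy aldehyde F1.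
   - Ph3PAuNTf2 then closes ring A to the dihydrofuran aldehyde F2.
   - The established silyl triflate/amine-then-DBU ylidene-butenolide protocol (Et3SiOTf, iPr2NEt, high dilution; then DBU) closes ring C to the 10-O-triethylsilyl macrocycle F3.
   - Et3N·3HF removes both silyl groups, and the route is rejoined at 17.

2. **Step 11.** Meyer–Schuster rearrangement of the tertiary propargylic alcohol, or 5-exo-dig participation of an acetal oxygen, may compete with the 5-endo-dig attack of C4–OH.
   - The fallback replaces π-acid catalysis with electrophilic halocyclisation and reduction.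
   - It sets out from 12. I2 and NaHCO3 in MeCN at 0 °C give the C2-iodo dihydrofuran F4, which cannot aromatise because C4 is quaternary.
   - Pd(PPh3)4 with Bu3SnH removes the iodine, and the route is rejoined at 13.

3. **Step 9.** Facial selectivity at C8 may be poor, or the vinyl iodide may suffer protodeiodination.

**Further compounds**
F1 | step 12 | hydroxy aldehyde (acetal of 12 hydrolysed) | O=C1OCC(=C1CO[Si](C)(C)C(C)(C)C)[C@@H](OC(C)=O)C[C@](C)(O)C#CC[C@](C)(O)C=O
F2 | step 12 | dihydrofuran aldehyde | O=C1OCC(=C1CO[Si](C)(C)C(C)(C)C)[C@@H](OC(C)=O)C[C@](C)(O)C2=CC[C@](C)(O2)C=O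
F3 | step 12 | 10-O-triethylsilyl macrocycle | CC(C)(C)[Si](C)(C)OCC1=C2/C(=C\[C@]3(C)CC=C(O3)[C@@](C)(O[Si](CC)(CC)CC)C[C@@H]2OC(C)=O)OC1=O
F4 | step 11 | C2-iodo dihydrofuran | O=C1OCC(=C1CO[Si](C)(C)C(C)(C)C)[C@@H](OC(C)=O)C[C@](C)(O)C2=C(I)C[C@](C)(O2)C(OC)OC
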